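**Plan**

1. Retrosynthetic cuts, in order: the O‑benzyl and O‑silyl groups; C5–H and C5–aryl of the oxolane (lactone carbonyl + aryllithium, then hydride); the aroyl C–C3 bond (2‑aryl‑1,3‑dithiane anion + butenolide); C4–C5 (CO inserted into a C4–I bond); finally C2–C3 and C4–CH(OH) (acetylene as C3/C4 plus two 4‑(benzyloxy)benzaldehydes).
2. Enabling feature: ring C5, the O–CH carbon bearing the 2,4‑dihydroxyphenyl group, can be held at the lactone level; O1–C5(=O)–C4=C3–C2 is then a butenolide ring whose β‑carbon is C3, so the aroyl carbon can be joined to C3 as a nucleophile (acyl anion equivalent, polarity reversal).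
3. Second feature: C2 and the exocyclic carbinol carbon are both ArCH–O centres (Ar = 4‑hydroxyphenyl) of like configuration on either side of C3–C4, so C2–C3–C4–CH(OH) is a latent C2‑symmetric 1,4‑diarylbut‑2‑yne‑1,4‑diol.
4. Forward: ynediol → Z‑iodo‑enediol → butenolide (ring atoms O1 and C2–C5 assembled by carbonylative lactonisation) → union with the dithiane at C3 → aryl and hydride at C5 → dithiane hydrolysis → desilylation and hydrogenolysis.
5. Stereochemistry: C2 and the carbinol carbon from one catalytic asymmetric (CBS) double reduction; C3 relayed from C2 (addition anti to the C2 aryl group); C4 from kinetic protonation anti to the new C3 substituent; C5 from hydride delivery anti to the C4 substituent.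

Key step: step 8

Remark: target ring numbering (O1; C2 bearing 4‑hydroxyphenyl; C3 bearing the aroyl group; C4 bearing the carbinol side chain; C5 bearing 2,4‑dihydroxyphenyl) is used in the text; the sense of the reduction in step 3 is assigned from the usual CBS model with the aryl group as the larger ketone substituent.

**Route**

Step 1
Reactants: 1 4‑(benzyloxy)benzaldehyde (2 equiv); 2 acetylene
Product: 4 1,4‑bis[4‑(benzyloxy)phenyl]but‑2‑yne‑1,4‑diol, via ethynylenebis(magnesium bromide) 3 (not isolated)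
Conditions: 2, EtMgBr (2 equiv), THF, 0 → 45 °C; then 1, 0 °C → rt; H2O
Reagents that add atoms: none
Why: Double deprotonation of acetylene gives the bis‑Grignard reagent, which adds twice to the non‑enolisable aldehyde (1,2‑addition of an alkynyl Grignard reagent); the racemic/meso mixture is acceptable because both carbinols are oxidised in step 2.

Step 2
Reactants: 4 1,4‑bis[4‑(benzyloxy)phenyl]but‑2‑yne‑1,4‑diol
Product: 5 1,4‑bis[4‑(benzyloxy)phenyl]but‑2‑yne‑1,4‑dione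
Conditions: activated MnO2 (excess), CH2Cl2, rt
Reagents that add atoms: none
Why: MnO2 oxidises benzylic‑propargylic alcohols selectively to the ynone and leaves the benzyl ethers untouched, which erases the uncontrolled carbinol configuration.

Step 3
Reactants: 5 1,4‑bis[4‑(benzyloxy)phenyl]but‑2‑yne‑1,4‑dione
Product: 6 (1S,4S)‑1,4‑bis[4‑(benzyloxy)phenyl]but‑2‑yne‑1,4‑diol
Conditions: (S)‑Me‑CBS (0.3 equiv), catecholborane (2.4 equiv), CH2Cl2, −78 °C; then MeOH, aq. NaHCO3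
Reagents that add atoms: none
Why: Corey–Bakshi–Shibata reduction of each aryl alkynyl ketone under catalyst control (aryl as the large group) should set both carbinol centres S, and the double reduction diverts most of the minor sense into the separable meso diol.

Step 4
Reactants: 6 (1S,4S)‑1,4‑bis[4‑(benzyloxy)phenyl]but‑2‑yne‑1,4‑diol
Product: 8 (1S,2Z,4R)‑1,4‑bis[4‑(benzyloxy)phenyl]‑2‑iodobut‑2‑ene‑1,4‑diol, via cyclic alkenylalanate 7 (not isolated)
Conditions: Red‑Al (3.5 equiv), THF, 0 °C → rt; then I2, THF, −78 → 0 °C; aq. Rochelle salt/Na2S2O3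
Reagents that add atoms: iodine, II
Why: Alkoxide‑directed trans‑hydroalumination places aluminium on the distal alkyne carbon in a five‑membered oxa‑alanate and iodinolysis with retention gives the Z‑iodoalkene; because the diol is C2‑symmetric either hydroxyl directs to the same product, and the carbinol centres are untouched (descriptors change only through CIP priorities).

Step 5
Reactants: 8 (1S,2Z,4R)‑1,4‑bis[4‑(benzyloxy)phenyl]‑2‑iodobut‑2‑ene‑1,4‑diol
Product: 9 (5R)‑5‑[4‑(benzyloxy)phenyl]‑3‑{(S)‑[4‑(benzyloxy)phenyl](hydroxy)methyl}furan‑2(5H)‑one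
Conditions: PdCl2(PPh3)2 (5 mol %), CO (1 atm), K2CO3, THF, 40 °C
Reagents that add atoms: carbon monoxide, [C-]#[O+]
Why: Oxidative addition to the C–I bond, CO insertion and capture of the acylpalladium by the cis‑disposed hydroxyl (carbonylative lactonisation of a Z‑γ‑iodo allylic alcohol) close the butenolide; the other hydroxyl could only give a four‑membered lactone and stays free.

Step 6
Reactants: 9 (5R)‑5‑[4‑(benzyloxy)phenyl]‑3‑{(S)‑[4‑(benzyloxy)phenyl](hydroxy)methyl}furan‑2(5H)‑one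
Product: 10 (5R)‑5‑[4‑(benzyloxy)phenyl]‑3‑{(S)‑[4‑(benzyloxy)phenyl][(tert‑butyldimethylsilyl)oxy]methyl}furan‑2(5H)‑one
Conditions: TBSOTf (1.2 equiv), 2,6‑lutidine, CH2Cl2, −78 °C
Reagents that add atoms: tert‑butyldimethylsilyl trifluoromethanesulfonate, CC(C)(C)[Si](C)(C)OS(=O)(=O)C(F)(F)F
Why: Silylation with a hindered, weakly basic amine removes the acidic O–H before the organolithium steps without epimerising the base‑sensitive C5 of the butenolide.

Step 7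
Reactants: 11 2,4‑bis(benzyloxy)benzaldehyde
Product: 12 2‑[2,4‑bis(benzyloxy)phenyl]‑1,3‑dithiane
Conditions: propane‑1,3‑dithiol (1.1 equiv), BF3·OEt2 (cat.), CH2Cl2, 0 °C
Reagents that add atoms: propane‑1,3‑dithiol, SCCCS
Why: Lewis‑acid‑catalysed dithioacetalisation of the aromatic aldehyde gives the Corey–Seebach acyl‑anion precursor.

Step 8
Reactants: 12 2‑[2,4‑bis(benzyloxy)phenyl]‑1,3‑dithiane; 10 (5R)‑5‑[4‑(benzyloxy)phenyl]‑3‑{(S)‑[4‑(benzyloxy)phenyl][(tert‑butyldimethylsilyl)oxy]methyl}furan‑2(5H)‑one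
Product: 15 (3R,4R,5R)‑4‑{2‑[2,4‑bis(benzyloxy)phenyl]‑1,3‑dithian‑2‑yl}‑5‑[4‑(benzyloxy)phenyl]‑3‑{(R)‑[4‑(benzyloxy)phenyl][(tert‑butyldimethylsilyl)oxy]methyl}oxolan‑2‑one, via 2‑lithio‑2‑[2,4‑bis(benzyloxy)phenyl]‑1,3‑dithiane 13 (not isolated), via lithium lactone enolate 14 (not isolated)
Conditions: 12 (1.3 equiv), n‑BuLi, THF, −78 → −30 °C; then 10, THF, −78 °C; then AcOH/THF, −78 °C
Reagents that add atoms: none
Why: Deprotonation of 12 gives the sulfur‑stabilised carbanion 13, an acyl‑anion equivalent that reverses the polarity of the aroyl carbon (Corey–Seebach umpolung), and 13 adds in conjugate fashion to C4 of the butenolide (C3 of the target), a β‑carbon that exists only because target C5 is held at the lactone oxidation level. The closest known reaction type is the conjugate addition of lithiated 2‑aryl‑1,3‑dithianes to butenolides followed by enolate quench, as used for lignan lactones. No ring is closed in this step. The new centre at lactone C4 is set by the adjacent C5 aryl group (attack anti to it, 4,5‑trans), and the centre at lactone C3 is set when enolate 14 is protonated at −78 °C from the face opposite to the bulky dithianyl group (kinetic protonation, 3,4‑cis). The step needs 1,4‑ over 1,2‑addition and addition over deprotonation at the benzylic C5–H, which the soft, delocalised anion and the low temperature should secure, while the silyl ether keeps the side‑chain oxygen from quenching the anion. The cold acetic acid quench should also forestall β‑elimination of silanolate from 14 and equilibration to the trans lactone.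

Step 9
Reactants: 16 4‑bromobenzene‑1,3‑diol
Product: 17 2,4‑bis(benzyloxy)‑1‑bromobenzene
Conditions: BnBr (2.2 equiv), K2CO3, DMF, rt
Reagents that add atoms: benzyl bromide, BrCc1ccccc1
Why: Williamson etherification of both phenols gives the precursor of the C5 aryl nucleophile.

Step 10
Reactants: 17 2,4‑bis(benzyloxy)‑1‑bromobenzene; 15 (3R,4R,5R)‑4‑{2‑[2,4‑bis(benzyloxy)phenyl]‑1,3‑dithian‑2‑yl}‑5‑[4‑(benzyloxy)phenyl]‑3‑{(R)‑[4‑(benzyloxy)phenyl][(tert‑butyldimethylsilyl)oxy]methyl}oxolan‑2‑one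
Product: 19 (3R,4R,5R)‑2‑[2,4‑bis(benzyloxy)phenyl]‑4‑{2‑[2,4‑bis(benzyloxy)phenyl]‑1,3‑dithian‑2‑yl}‑5‑[4‑(benzyloxy)phenyl]‑3‑{(R)‑[4‑(benzyloxy)phenyl][(tert‑butyldimethylsilyl)oxy]methyl}oxolan‑2‑ol, via [2,4‑bis(benzyloxy)phenyl]lithium 18 (not isolated)
Conditions: 17 (2.5 equiv), n‑BuLi, THF, −78 °C; then 15, −78 °C; H2O
Reagents that add atoms: none
Why: Bromine–lithium exchange gives the aryllithium, which should add once to the lactone carbonyl at −78 °C because the lithium hemiketal alkoxide persists until work‑up; no existing stereocentre is touched and the new hemiketal centre (both configurations, in equilibrium with the hydroxy ketone) is removed in step 11.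

Step 11
Reactants: 19 (3R,4R,5R)‑2‑[2,4‑bis(benzyloxy)phenyl]‑4‑{2‑[2,4‑bis(benzyloxy)phenyl]‑1,3‑dithian‑2‑yl}‑5‑[4‑(benzyloxy)phenyl]‑3‑{(R)‑[4‑(benzyloxy)phenyl][(tert‑butyldimethylsilyl)oxy]methyl}oxolan‑2‑ol
Product: 20 2‑[2,4‑bis(benzyloxy)phenyl]‑2‑[(2R,3R,4S,5R)‑5‑[2,4‑bis(benzyloxy)phenyl]‑2‑[4‑(benzyloxy)phenyl]‑4‑{(R)‑[4‑(benzyloxy)phenyl][(tert‑butyldimethylsilyl)oxy]methyl}oxolan‑3‑yl]‑1,3‑dithiane
Conditions: Et3SiH (5 equiv), BF3·OEt2 (2 equiv), CH2Cl2, −78 °C; Et3N then aq. NaHCO3 at −78 °C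
Reagents that add atoms: none
Why: Ionisation of the hemiketal gives the aryl‑stabilised cyclic oxocarbenium ion and silane hydride is delivered to C5 from the face opposite to the C4 and C3 substituents, leaving the C5 aryl group cis to the C4 side chain (ionic reduction of 2‑aryl lactols); −78 °C and the cold basic quench are meant to prevent re‑ionisation of the product.

Step 12
Reactants: 20 2‑[2,4‑bis(benzyloxy)phenyl]‑2‑[(2R,3R,4S,5R)‑5‑[2,4‑bis(benzyloxy)phenyl]‑2‑[4‑(benzyloxy)phenyl]‑4‑{(R)‑[4‑(benzyloxy)phenyl][(tert‑butyldimethylsilyl)oxy]methyl}oxolan‑3‑yl]‑1,3‑dithiane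
Product: 21 [2,4‑bis(benzyloxy)phenyl][(2R,3R,4S,5R)‑5‑[2,4‑bis(benzyloxy)phenyl]‑2‑[4‑(benzyloxy)phenyl]‑4‑{(R)‑[4‑(benzyloxy)phenyl][(tert‑butyldimethylsilyl)oxy]methyl}oxolan‑3‑yl]methanone
Conditions: MeI (excess), CaCO3, MeCN/H2O (9:1), 45 °C
Reagents that add atoms: water, O
Why: Alkylative hydrolysis of the dithiane (S‑methylation, then hydrolysis of the sulfonium salt) under buffered, non‑oxidising conditions should spare the electron‑rich rings and the enolisable stereocentre C3.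

Step 13
Reactants: 21 [2,4‑bis(benzyloxy)phenyl][(2R,3R,4S,5R)‑5‑[2,4‑bis(benzyloxy)phenyl]‑2‑[4‑(benzyloxy)phenyl]‑4‑{(R)‑[4‑(benzyloxy)phenyl][(tert‑butyldimethylsilyl)oxy]methyl}oxolan‑3‑yl]methanone
Product: 22 [2,4‑bis(benzyloxy)phenyl][(2R,3R,4R,5R)‑5‑[2,4‑bis(benzyloxy)phenyl]‑2‑[4‑(benzyloxy)phenyl]‑4‑{(R)‑[4‑(benzyloxy)phenyl](hydroxy)methyl}oxolan‑3‑yl]methanone
Conditions: HF·pyridine, pyridine/THF, 0 °C → rt
Reagents that add atoms: none
Why: Fluoride cleaves the Si–O bond under buffered, weakly acidic conditions that avoid enolisation at C3 and β‑elimination of the ring oxygen (the C4 descriptor changes from S to R only through CIP priorities).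

Step 14
Reactants: 22 [2,4‑bis(benzyloxy)phenyl][(2R,3R,4R,5R)‑5‑[2,4‑bis(benzyloxy)phenyl]‑2‑[4‑(benzyloxy)phenyl]‑4‑{(R)‑[4‑(benzyloxy)phenyl](hydroxy)methyl}oxolan‑3‑yl]methanone
Product: 23 (2,4‑dihydroxyphenyl)[(2R,3R,4R,5R)‑5‑(2,4‑dihydroxyphenyl)‑4‑[(R)‑hydroxy(4‑hydroxyphenyl)methyl]‑2‑(4‑hydroxyphenyl)oxolan‑3‑yl]methanone
Conditions: H2 (1 atm), 10% Pd/C, EtOAc/MeOH, rt
Reagents that add atoms: none
Why: Hydrogenolysis of the six aryl benzyl ethers under neutral conditions, stopped after uptake of six equivalents, should leave the three secondary benzylic C–O bonds and the aryl ketone, which react more slowly than O‑benzyl groups.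

**Compound list**

1 | 4‑(benzyloxy)benzaldehyde | O=Cc1ccc(OCc2ccccc2)cc1 | starting material
2 | acetylene | C#C | starting material
3 | ethynylenebis(magnesium bromide) | Br[Mg]C#C[Mg]Br | intermediate
4 | 1,4‑bis[4‑(benzyloxy)phenyl]but‑2‑yne‑1,4‑diol (racemic and meso forms) | OC(C#CC(O)c1ccc(OCc2ccccc2)cc1)c1ccc(OCc2ccccc2)cc1 | intermediate
5 | 1,4‑bis[4‑(benzyloxy)phenyl]but‑2‑yne‑1,4‑dione | O=C(C#CC(=O)c1ccc(OCc2ccccc2)cc1)c1ccc(OCc2ccccc2)cc1 | intermediate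
6 | (1S,4S)‑1,4‑bis[4‑(benzyloxy)phenyl]but‑2‑yne‑1,4‑diol | O[C@H](C#C[C@@H](O)c1ccc(OCc2ccccc2)cc1)c1ccc(OCc2ccccc2)cc1 | intermediate
7 | cyclic alkenylalanate (disodium salt; Al bound to the iodine‑bearing carbon of 8 and to the cis hydroxyl oxygen) | [Na+].[Na+].COCCO[Al-]1(OCCOC)O[C@@H](c2ccc(OCc3ccccc3)cc2)C=C1[C@@H]([O-])c1ccc(OCc2ccccc2)cc1 | intermediate
8 | (1S,2Z,4R)‑1,4‑bis[4‑(benzyloxy)phenyl]‑2‑iodobut‑2‑ene‑1,4‑diol | O[C@H](/C=C(\I)[C@@H](O)c1ccc(OCc2ccccc2)cc1)c1ccc(OCc2ccccc2)cc1 | intermediate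
9 | (5R)‑5‑[4‑(benzyloxy)phenyl]‑3‑{(S)‑[4‑(benzyloxy)phenyl](hydroxy)methyl}furan‑2(5H)‑one | C1=C([C@@H](O)c2ccc(OCc3ccccc3)cc2)C(=O)O[C@H]1c1ccc(OCc2ccccc2)cc1 | intermediate
10 | (5R)‑5‑[4‑(benzyloxy)phenyl]‑3‑{(S)‑[4‑(benzyloxy)phenyl][(tert‑butyldimethylsilyl)oxy]methyl}furan‑2(5H)‑one | C1=C([C@@H](O[Si](C)(C)C(C)(C)C)c2ccc(OCc3ccccc3)cc2)C(=O)O[C@H]1c1ccc(OCc2ccccc2)cc1 | intermediate
11 | 2,4‑bis(benzyloxy)benzaldehyde | O=Cc1ccc(OCc2ccccc2)cc1OCc1ccccc1 | starting material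
12 | 2‑[2,4‑bis(benzyloxy)phenyl]‑1,3‑dithiane | C1(c2ccc(OCc3ccccc3)cc2OCc2ccccc2)SCCCS1 | intermediate
13 | 2‑lithio‑2‑[2,4‑bis(benzyloxy)phenyl]‑1,3‑dithiane | [Li]C1(c2ccc(OCc3ccccc3)cc2OCc2ccccc2)SCCCS1 | intermediate
14 | lithium enolate of lactone 15 | [Li]OC1=C([C@@H](O[Si](C)(C)C(C)(C)C)c2ccc(OCc3ccccc3)cc2)[C@@H](C2(c3ccc(OCc4ccccc4)cc3OCc3ccccc3)SCCCS2)[C@H](c2ccc(OCc3ccccc3)cc2)O1 | intermediate
15 | (3R,4R,5R)‑4‑{2‑[2,4‑bis(benzyloxy)phenyl]‑1,3‑dithian‑2‑yl}‑5‑[4‑(benzyloxy)phenyl]‑3‑{(R)‑[4‑(benzyloxy)phenyl][(tert‑butyldimethylsilyl)oxy]methyl}oxolan‑2‑one | C1(c2ccc(OCc3ccccc3)cc2OCc2ccccc2)(SCCCS1)[C@@H]1[C@H]([C@@H](O[Si](C)(C)C(C)(C)C)c2ccc(OCc3ccccc3)cc2)C(=O)O[C@H]1c1ccc(OCc2ccccc2)cc1 | intermediate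
16 | 4‑bromobenzene‑1,3‑diol | Oc1ccc(Br)c(O)c1 | starting material
17 | 2,4‑bis(benzyloxy)‑1‑bromobenzene | Brc1ccc(OCc2ccccc2)cc1OCc1ccccc1 | intermediate
18 | [2,4‑bis(benzyloxy)phenyl]lithium | [Li]c1ccc(OCc2ccccc2)cc1OCc1ccccc1 | intermediate
19 | (3R,4R,5R)‑2‑[2,4‑bis(benzyloxy)phenyl]‑4‑{2‑[2,4‑bis(benzyloxy)phenyl]‑1,3‑dithian‑2‑yl}‑5‑[4‑(benzyloxy)phenyl]‑3‑{(R)‑[4‑(benzyloxy)phenyl][(tert‑butyldimethylsilyl)oxy]methyl}oxolan‑2‑ol (both configurations at C2) | C1(c2ccc(OCc3ccccc3)cc2OCc2ccccc2)(SCCCS1)[C@@H]1[C@H]([C@@H](O[Si](C)(C)C(C)(C)C)c2ccc(OCc3ccccc3)cc2)C(O)(c2ccc(OCc3ccccc3)cc2OCc2ccccc2)O[C@H]1c1ccc(OCc2ccccc2)cc1 | intermediate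
20 | 2‑[2,4‑bis(benzyloxy)phenyl]‑2‑[(2R,3R,4S,5R)‑5‑[2,4‑bis(benzyloxy)phenyl]‑2‑[4‑(benzyloxy)phenyl]‑4‑{(R)‑[4‑(benzyloxy)phenyl][(tert‑butyldimethylsilyl)oxy]methyl}oxolan‑3‑yl]‑1,3‑dithiane | C1(c2ccc(OCc3ccccc3)cc2OCc2ccccc2)(SCCCS1)[C@@H]1[C@H]([C@@H](O[Si](C)(C)C(C)(C)C)c2ccc(OCc3ccccc3)cc2)[C@H](c2ccc(OCc3ccccc3)cc2OCc2ccccc2)O[C@H]1c1ccc(OCc2ccccc2)cc1 | intermediate
21 | [2,4‑bis(benzyloxy)phenyl][(2R,3R,4S,5R)‑5‑[2,4‑bis(benzyloxy)phenyl]‑2‑[4‑(benzyloxy)phenyl]‑4‑{(R)‑[4‑(benzyloxy)phenyl][(tert‑butyldimethylsilyl)oxy]methyl}oxolan‑3‑yl]methanone | O=C(c1ccc(OCc2ccccc2)cc1OCc1ccccc1)[C@@H]1[C@H]([C@@H](O[Si](C)(C)C(C)(C)C)c2ccc(OCc3ccccc3)cc2)[C@H](c2ccc(OCc3ccccc3)cc2OCc2ccccc2)O[C@H]1c1ccc(OCc2ccccc2)cc1 | intermediate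
22 | [2,4‑bis(benzyloxy)phenyl][(2R,3R,4R,5R)‑5‑[2,4‑bis(benzyloxy)phenyl]‑2‑[4‑(benzyloxy)phenyl]‑4‑{(R)‑[4‑(benzyloxy)phenyl](hydroxy)methyl}oxolan‑3‑yl]methanone | O=C(c1ccc(OCc2ccccc2)cc1OCc1ccccc1)[C@@H]1[C@H]([C@@H](O)c2ccc(OCc3ccccc3)cc2)[C@H](c2ccc(OCc3ccccc3)cc2OCc2ccccc2)O[C@H]1c1ccc(OCc2ccccc2)cc1 | intermediate
23 | (2,4‑dihydroxyphenyl)[(2R,3R,4R,5R)‑5‑(2,4‑dihydroxyphenyl)‑4‑[(R)‑hydroxy(4‑hydroxyphenyl)methyl]‑2‑(4‑hydroxyphenyl)oxolan‑3‑yl]methanone | O=C(c1ccc(O)cc1O)[C@@H]1[C@H]([C@@H](O)c2ccc(O)cc2)[C@H](c2ccc(O)cc2O)O[C@H]1c1ccc(O)cc1 | target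

**Step count and risks**

Total steps: 14. Longest linear sequence: 12 steps (steps 1–6, 8, 10–14, from 1 and 2 to 23).

The three steps most likely to fail are 8, 10 and 11.

Step 8. The hindered, ortho‑substituted anion 13 may act as a base toward the acidic benzylic C5–H of the 5‑aryl butenolide (furanolate formation and loss of configuration at C5) or add too slowly, and enolate 14 may expel silanolate before it is protonated. The fallback sets out from 10 and introduces the aroyl carbon first as a smaller carboxyl‑anion equivalent, leaving the aryl–acyl bond for a later cross‑coupling. Tris(methylsulfanyl)methane is lithiated with n‑BuLi to tris(methylsulfanyl)methyllithium F1, which is added to 10 at −78 °C to give the lithium lactone enolate F2. Cold protonation as in step 8 should give the tris(methylsulfanyl)methyl lactone F3, the group being bulky enough to direct protonation in the same sense. Addition of 18 as in step 10 gives the hemiketal F4, and ionic reduction as in step 11 gives the oxolane F5. Hg(II)‑assisted hydrolysis of the orthothioester (HgCl2, CaCO3, aq. MeCN) gives the S‑methyl thioester F6. Fukuyama coupling of F6 with [2,4‑bis(benzyloxy)phenyl]zinc chloride F7 (from 18 and ZnCl2; PdCl2(PPh3)2, THF) gives the ketone, and the route is rejoined at 21.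

Step 10. The basic aryllithium may enolise the hindered cis‑disubstituted lactone at C3 (recovered or epimerised lactone) instead of adding, or add twice. The fallback sets out from 15: ring opening with N,O‑dimethylhydroxylamine hydrochloride and AlMe3 (CH2Cl2, 0 °C → rt) gives the hydroxy Weinreb amide F8. The less basic [2,4‑bis(benzyloxy)phenyl]magnesium bromide F9 (from 17 and Mg, THF) then acylates once, and the resulting hydroxy ketone closes on work‑up to hemiketal 19, where the route is rejoined.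

Step 11. The Lewis acid may re‑ionise the product at C5 (2,4‑dialkoxybenzyl cation), which would epimerise the all‑cis C3/C4/C5 array to the more stable trans isomer, or ionise the benzylic silyl ether. The fallback sets out from 19 and makes the C5–H bond by hydrogen‑atom transfer, so that the product never meets acid. The dithiane is hydrolysed first (MeI, CaCO3, aq. MeCN) to the keto hemiketal F10. Thiophenol and BF3·OEt2 at −78 °C convert F10 into the S‑phenyl monothioketal F11, whose configuration at C5 is irrelevant. Bu3SnH/AIBN (toluene, 80 °C) then reduces the C–S bond through the planar C5 radical, which should take hydrogen from the face opposite to the C4 side chain, and the route is rejoined at 21.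

**Further compounds**

F1 | step 8 | tris(methylsulfanyl)methyllithium | [Li]C(SC)(SC)SC
F2 | step 8 | lithium enolate of lactone F3 | [Li]OC1=C([C@@H](O[Si](C)(C)C(C)(C)C)c2ccc(OCc3ccccc3)cc2)[C@@H](C(SC)(SC)SC)[C@H](c2ccc(OCc3ccccc3)cc2)O1
F3 | step 8 | (3R,4R,5R)‑5‑[4‑(benzyloxy)phenyl]‑3‑{(R)‑[4‑(benzyloxy)phenyl][(tert‑butyldimethylsilyl)oxy]methyl}‑4‑[tris(methylsulfanyl)methyl]oxolan‑2‑one | C(SC)(SC)(SC)[C@@H]1[C@H]([C@@H](O[Si](C)(C)C(C)(C)C)c2ccc(OCc3ccccc3)cc2)C(=O)O[C@H]1c1ccc(OCc2ccccc2)cc1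
F4 | step 8 | 2‑[2,4‑bis(benzyloxy)phenyl]oxolan‑2‑ol (hemiketal) derived from F3, both configurations at C2 | C(SC)(SC)(SC)[C@@H]1[C@H]([C@@H](O[Si](C)(C)C(C)(C)C)c2ccc(OCc3ccccc3)cc2)C(O)(c2ccc(OCc3ccccc3)cc2OCc2ccccc2)O[C@H]1c1ccc(OCc2ccccc2)cc1
F5 | step 8 | (2R,3R,4S,5R)‑5‑[2,4‑bis(benzyloxy)phenyl]‑2‑[4‑(benzyloxy)phenyl]‑4‑{(R)‑[4‑(benzyloxy)phenyl][(tert‑butyldimethylsilyl)oxy]methyl}‑3‑[tris(methylsulfanyl)methyl]oxolane | C(SC)(SC)(SC)[C@@H]1[C@H]([C@@H](O[Si](C)(C)C(C)(C)C)c2ccc(OCc3ccccc3)cc2)[C@H](c2ccc(OCc3ccccc3)cc2OCc2ccccc2)O[C@H]1c1ccc(OCc2ccccc2)cc1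
F6 | step 8 | S‑methyl (2R,3R,4S,5R)‑5‑[2,4‑bis(benzyloxy)phenyl]‑2‑[4‑(benzyloxy)phenyl]‑4‑{(R)‑[4‑(benzyloxy)phenyl][(tert‑butyldimethylsilyl)oxy]methyl}oxolane‑3‑carbothioate | CSC(=O)[C@@H]1[C@H]([C@@H](O[Si](C)(C)C(C)(C)C)c2ccc(OCc3ccccc3)cc2)[C@H](c2ccc(OCc3ccccc3)cc2OCc2ccccc2)O[C@H]1c1ccc(OCc2ccccc2)cc1
F7 | step 8 | [2,4‑bis(benzyloxy)phenyl]zinc chloride | Cl[Zn]c1ccc(OCc2ccccc2)cc1OCc1ccccc1
F8 | step 10 | (2R,3R,4R)‑3‑{2‑[2,4‑bis(benzyloxy)phenyl]‑1,3‑dithian‑2‑yl}‑4‑[4‑(benzyloxy)phenyl]‑2‑{(R)‑[4‑(benzyloxy)phenyl][(tert‑butyldimethylsilyl)oxy]methyl}‑4‑hydroxy‑N‑methoxy‑N‑methylbutanamide | C1(c2ccc(OCc3ccccc3)cc2OCc2ccccc2)(SCCCS1)[C@H]([C@H]([C@@H](O[Si](C)(C)C(C)(C)C)c1ccc(OCc2ccccc2)cc1)C(=O)N(C)OC)[C@@H](O)c1ccc(OCc2ccccc2)cc1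
F9 | step 10 | [2,4‑bis(benzyloxy)phenyl]magnesium bromide | Br[Mg]c1ccc(OCc2ccccc2)cc1OCc1ccccc1
F10 | step 11 | keto hemiketal: 19 with the dithiane replaced by C=O, both configurations at the hemiketal carbon | O=C(c1ccc(OCc2ccccc2)cc1OCc1ccccc1)[C@@H]1[C@H]([C@@H](O[Si](C)(C)C(C)(C)C)c2ccc(OCc3ccccc3)cc2)C(O)(c2ccc(OCc3ccccc3)cc2OCc2ccccc2)O[C@H]1c1ccc(OCc2ccccc2)cc1
F11 | step 11 | S‑phenyl monothioketal: F10 with the hemiketal OH replaced by SPh, both configurations at that carbon | O=C(c1ccc(OCc2ccccc2)cc1OCc1ccccc1)[C@@H]1[C@H]([C@@H](O[Si](C)(C)C(C)(C)C)c2ccc(OCc3ccccc3)cc2)C(Sc2ccccc2)(c2ccc(OCc3ccccc3)cc2OCc2ccccc2)O[C@H]1c1ccc(OCc2ccccc2)cc1
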